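Remark: the identifier is taken to stand for exactly the achiral compound of the SMILES string, methyl 7-hydroxy-5-[2-(4-hydroxyphenyl)ethyl]-2,2-dimethyl-8-(3-methylbut-2-enyl)-2H-chromene-6-carboxylate (18). Chromene numbering is used for 18 and benzoate numbering for the open-ring intermediates.

## Analysis of the target

Target 18 is a 2,2-dimethyl-2H-chromene whose benzene ring (ring A) carries no hydrogen. C5 bears a CH2CH2 chain (Cα on C5) ending in a 4-hydroxyphenyl group (ring C), C6 a methyl ester, C7 a hydroxyl and C8 a prenyl group, and C4a/C8a are fused to the pyran (ring B). There is no stereocentre: the C3=C4 double bond is held cis by ring B and the prenyl alkene ends in two identical methyl groups. The sensitive parts are the electron-rich chromene (acid, electrophiles, oxidants), the prenyl group ortho to the C7 hydroxyl (acid closes it to a chroman), two free phenols, and a salicylate-type ester whose parent acid decarboxylates easily. The difficulty is regiochemical: six different substituents must be set in one order around ring A, and two pairs of positions are easily confused, C6 versus C8 (both ortho to the C7 oxygen) and C8 versus C4a (both ortho to the C8a oxygen). Without ring B and the prenyl group, ring A is a β-resorcylate: C6 has the alkyl-bearing C5 on one side and the oxygen-bearing C7 on the other, and the C8a oxygen is para to C6 and meta to the C7 oxygen. That is the pattern an aryne with two meta-disposed alkoxy groups gives when a carbon nucleophile adds to the aryne carbon remote from the neighbouring alkoxy group and an electrophile is caught at the other. The plan rests on the neighbouring pair C5/C6 with the C7 oxygen beside it: C5–Cα and C6–CO2 are made in one flask, and C8 and C4a are then addressed in that order through the phenols.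

## Retrosynthetic reasoning

Ring B is removed first. Cutting O1–C2 and C4a–C4 of 18 leads to the prenylated resorcylate 15 and 3-methylbut-2-enal (16). The chromene is the most fragile part and should appear last. The cut is also regiochemically safe at this stage: in 15 the carbon between the two ring-A oxygens is already occupied, so the only free carbon ortho to a ring-A hydroxyl is the one that becomes C4a. The forward reaction is a condensation to ortho-quinone methide 17 followed by oxa-6π closure.

The C8–prenyl bond is cut next, giving triphenol ester 12 and 1-bromo-3-methylbut-2-ene (13). The order matters: the carbon between the oxygens is the intrinsically preferred site of a resorcylate for both C-alkylation and chromene annulation. If ring B were made first it would fuse at the wrong carbon, so the prenyl group goes there first and doubles as the blocking group. The forward reaction has to alkylate carbon rather than oxygen, at this carbon rather than at the future C4a, and on ring A rather than ring C.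

The three aryl O–CH3 bonds and the ester O–CH3 bond are then traced back from 12 through trimethyl ether ester 11 to acid 10. Methyl ethers are chosen because they survive organolithium chemistry. They are removed by Lewis-acid ether cleavage at the one point where the molecule has neither an alkene nor ring B, which is why deprotection precedes prenylation. The acid is esterified beforehand so that no free β-resorcylic acid has to be handled.

The key disconnection cuts C5–Cα and C6–CO2 of 10 together. It leads to 2-(4-methoxyphenyl)ethyllithium (3), 1-fluoro-3,5-dimethoxybenzene (4) and carbon dioxide (5), by way of aryne 7. No other cut puts two carbon substituents on adjacent, fully flanked ring positions in one operation while the two oxygens are already in the right places in a commercial arene. The forward reaction must deprotonate 4 next to fluorine, add carbon to the aryne carbon remote from the adjacent methoxy group, and trap aryllithium 8 with 5.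

Organolithium 3 is traced back by halogen–lithium exchange to iodide 2 and from there to commercial alcohol 1. This keeps the supply of the key-step precursors to two routine operations, so that the risk sits in the key step.

## Alternatives that were turned down

Alternative 1: Ring A itself is opened at C5–C6 and C8–C8a and built from the prenylated acetoacetate A1 (methyl 7-methyl-3-oxooct-6-enoate) and the enoate A2 (methyl (E)-5-(4-hydroxyphenyl)pent-2-enoate). Under an alkoxide base the doubly activated carbon of A1 adds to A2 (Michael), and the adduct closes by Dieckmann condensation to the racemic trans cyclohexane-1,3-dione A3. Dehydrogenation of A3 would give 15, and the end game would be the same as here.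
- For: the prenyl group sits on C8 by construction, so there is no C8/C4a competition. On this point the alternative is stronger than the chosen route.
- Against: A3 is one oxidation level below the arene. It must be aromatised with the prenyl alkene and the electron-rich phenol of ring C present, and the usual oxidants for cyclic 1,3-diones (halogens, quinones, hot noble metals) attack or isomerise both. Two stereocentres are made only to be destroyed, and A2 needs several steps.
- Comparison: the length is similar. The chosen route keeps ring A aromatic throughout and puts its uncertainty into a bond-forming step with close precedent instead of an oxidation. The price is the selectivity problem of step 6, for which a sigmatropic fallback exists.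

Alternative 2: Ring B is disconnected at C8a–O1, C4a–C4 and O1–C2. The aryne A4 (3-bromo-5-methoxybenzyne), set free by fluoride from a silyl triflate precursor, takes up the C=O of 16; the four-membered adduct opens to an ortho-quinone methide that closes by oxa-6π electrocyclisation to A5 (5-bromo-7-methoxy-2,2-dimethyl-2H-chromene).
- For: the position of ring B is fixed by the polarisation of the aryne (bromine sends the oxygen to the remote carbon), and the bromine on C5 is a handle for the chain. On the C4a question this is stronger than the chosen route, where ring B is placed correctly only because C8 is blocked first.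
- Against: A5 carries three of the six ring-A substituents. The carboxyl group would have to be inserted at C6 between two occupied carbons, in competition with C8 (both ortho to the methoxy group). The prenyl group would follow, and the C7 methyl ether would then have to be cleaved in the presence of a chromene and a prenyl group, which the usual ether-cleaving conditions do not tolerate.
- Comparison: it spends the aryne on bonds that a simple condensation also makes and leaves the crowded C5/C6 pair for late, uncertain steps. The chosen route does the opposite and is shorter.

Alternative 3: C5–Cα and C4a–C4 are cut from the aryl iodide A6 (1-iodo-2,4-bis(methoxymethoxy)-3-(3-methylbut-2-enyl)benzene). Under Catellani conditions (a palladium catalyst, a strained bicyclic alkene as transient mediator, a carbonate base) the C–H ortho to iodine is alkylated by the iodide A7 (1-(2-iodoethyl)-4-(methoxymethoxy)benzene). The ipso carbon then undergoes Heck coupling with A8 (2-methylbut-3-en-2-ol) to give A9.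
- For: it is convergent, one step sets the chain on C5 and the three-carbon unit of ring B, and the prenyl group is already on C8 (put there by metalation between two acetal oxygens, a very reliable site). On C8 it is stronger than the chosen route.
- Against: A9 has no carbon on C6. The ester would have to enter at the last ring-A C–H, flanked by the chain and an acetal oxygen, in competition with metalation on ring C. The prenyl alkene can interfere with the palladium catalysis and A7 has β-hydrogens. Closing ring B from the E-configured allylic alcohol and removing three acetals both need acid while a prenyl group sits ortho to a phenol oxygen.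
- Comparison: more steps remain after the key step and the hardest substituent, the C6 carboxyl, is still missing. The chosen route installs it in the key step.

Key step: step 3

## Route

Step 1
Reactants: 1 2-(4-methoxyphenyl)ethanol
Product: 2 1-(2-iodoethyl)-4-methoxybenzene
Conditions: I2, PPh3, imidazole, CH2Cl2, 0 °C → rt
Reagents that add atoms: iodine, [I][I]
Why: Appel-type iodination of a primary alcohol; the alkoxyphosphonium ion is displaced by iodide in an SN2 step and the anisole ring is untouched.

Step 2
Reactants: 2 1-(2-iodoethyl)-4-methoxybenzene
Product: 3 2-(4-methoxyphenyl)ethyllithium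
Conditions: t-BuLi (2.0 equiv), Et2O/pentane, −78 °C, 30 min; the solution is carried cold into step 3
Reagents that add atoms: tert-butyllithium, [Li]C(C)(C)C
Why: Iodine–lithium exchange on a primary alkyl iodide; the second equivalent of tert-butyllithium destroys the tert-butyl iodide formed, which makes the exchange irreversible. At −78 °C the exchange is far faster than ring lithiation of the anisole.

Step 3
Reactants: 3 2-(4-methoxyphenyl)ethyllithium; 4 1-fluoro-3,5-dimethoxybenzene; 5 carbon dioxide
Product: 10 2,4-dimethoxy-6-[2-(4-methoxyphenyl)ethyl]benzoic acid, via (2-fluoro-4,6-dimethoxyphenyl)lithium 6 (not isolated), via 3,5-dimethoxybenzyne 7 (not isolated), via aryllithium adduct 8 (not isolated), via lithium carboxylate 9 (not isolated)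
Conditions: 4 (1.0 equiv) added to 3 (2.3 equiv), THF/Et2O/pentane, −78 °C, 1 h; → −10 °C, 2 h; −78 °C, 5 (dry gas) → rt; 1 M HCl
Reagents that add atoms: none
Why: This is the tandem aryne generation, carbolithiation and electrophilic trapping known for 3,5-dialkoxyfluorobenzenes (closest type: three-component vicinal difunctionalisation of an aryne by an organolithium and an electrophile). The first equivalent of 3 removes the ring proton flanked by fluorine and a methoxy group, the most acidic C–H of 4, to give 6, which on warming loses LiF and becomes aryne 7. A second equivalent of 3 adds to 7 and forms the C5–Cα bond; the resulting aryllithium 8 persists until 5 is passed in at −78 °C, which forms the C6–carboxyl bond as carboxylate 9, and acid liberates 10. No ring is closed and no stereocentre is formed. The step needs regiocontrol in the addition: the methoxy group next to the triple bond withdraws σ-electrons and distorts the aryne, so carbon attacks the remote aryne carbon (the one that bore fluorine) and the negative charge develops in the in-plane orbital ortho to that oxygen, where lithium is also coordinated. It also needs chemoselectivity among the nucleophiles: the primary alkyllithium 3, present in excess, is far more reactive toward 7 than the fluorine-stabilised 6 or the doubly ortho-substituted 8, which limits biaryl formation. Deprotonation of 4 between the two methoxy groups would be unproductive, since that anion has no leaving group beside it and merely ends as a separable acid.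

Step 4
Reactants: 10 2,4-dimethoxy-6-[2-(4-methoxyphenyl)ethyl]benzoic acid
Product: 11 methyl 2,4-dimethoxy-6-[2-(4-methoxyphenyl)ethyl]benzoate
Conditions: MeI, K2CO3, DMF, rt
Reagents that add atoms: iodomethane, CI
Why: O-alkylation of the carboxylate (SN2 at methyl) sidesteps the doubly ortho-substituted carbonyl carbon, which makes acid-catalysed esterification of such acids sluggish.

Step 5
Reactants: 11 methyl 2,4-dimethoxy-6-[2-(4-methoxyphenyl)ethyl]benzoate
Product: 12 methyl 2,4-dihydroxy-6-[2-(4-hydroxyphenyl)ethyl]benzoate
Conditions: BBr3 (4.5 equiv), CH2Cl2, −78 °C → rt; ice-water
Reagents that add atoms: none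
Why: Lewis-acid cleavage of aryl methyl ethers: each ether oxygen binds boron and bromide removes the methyl group by SN2, while the less basic ester is attacked more slowly and should survive at or below room temperature. Doing this before the prenyl group and ring B exist keeps BBr3 and HBr away from any alkene.

Step 6
Reactants: 12 methyl 2,4-dihydroxy-6-[2-(4-hydroxyphenyl)ethyl]benzoate; 13 1-bromo-3-methylbut-2-ene
Product: 15 methyl 2,4-dihydroxy-6-[2-(4-hydroxyphenyl)ethyl]-3-(3-methylbut-2-enyl)benzoate, via sodium phenolate 14 (not isolated)
Conditions: NaH (1.05 equiv), toluene, 0 °C → rt; then 13 (1.1 equiv), rt → 45 °C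
Reagents that add atoms: none
Why: Ortho C-alkylation of a sodium phenolate in a non-polar medium (the classical heterogeneous C-allylation of phenolates): one equivalent of NaH ionises only the most acidic hydroxyl, the one para to the ester, and the tight ion pair in toluene disfavours O-alkylation. Of the two carbons ortho to the phenolate oxygen, the one between the two oxygens (C8 of the target) is the more electron-rich and the less hindered, the other being flanked by the phenethyl chain; the dienone formed by SN2 attack on 13 re-aromatises by proton transfer.

Step 7
Reactants: 15 methyl 2,4-dihydroxy-6-[2-(4-hydroxyphenyl)ethyl]-3-(3-methylbut-2-enyl)benzoate; 16 3-methylbut-2-enal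
Product: 18 methyl 7-hydroxy-5-[2-(4-hydroxyphenyl)ethyl]-2,2-dimethyl-8-(3-methylbut-2-enyl)-2H-chromene-6-carboxylate, via ortho-quinone methide 17 (not isolated)
Conditions: 16 (2.5 equiv), ethylenediammonium diacetate (20 mol%), toluene, reflux
Reagents that add atoms: none
Why: Amine-salt-catalysed chromene annulation (formal [3+3]: Knoevenagel-type condensation, then oxa-6π electrocyclisation). The iminium ion of 16 is attacked by the only unsubstituted ring-A carbon ortho to a hydroxyl, loss of the amine gives ortho-quinone methide 17, and 17 closes through the oxygen para to the ester to form ring B. The isolated phenol of ring C is too weak a carbon nucleophile for this catalyst.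

## Compound list

1 | 2-(4-methoxyphenyl)ethanol | COc1ccc(CCO)cc1 | starting material
2 | 1-(2-iodoethyl)-4-methoxybenzene | COc1ccc(CCI)cc1 | intermediate
3 | 2-(4-methoxyphenyl)ethyllithium (prepared and used as a solution) | [Li]CCc1ccc(OC)cc1 | intermediate
4 | 1-fluoro-3,5-dimethoxybenzene | COc1cc(F)cc(OC)c1 | starting material
5 | carbon dioxide | O=C=O | starting material
6 | (2-fluoro-4,6-dimethoxyphenyl)lithium | [Li]c1c(F)cc(OC)cc1OC | intermediate
7 | 3,5-dimethoxybenzyne (1,2-didehydro-3,5-dimethoxybenzene) | COC1=CC(OC)=CC#C1 | intermediate
8 | {2,4-dimethoxy-6-[2-(4-methoxyphenyl)ethyl]phenyl}lithium | [Li]c1c(OC)cc(OC)cc1CCc1ccc(OC)cc1 | intermediate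
9 | lithium 2,4-dimethoxy-6-[2-(4-methoxyphenyl)ethyl]benzoate | [Li+].COc1cc(OC)c(C([O-])=O)c(CCc2ccc(OC)cc2)c1 | intermediate
10 | 2,4-dimethoxy-6-[2-(4-methoxyphenyl)ethyl]benzoic acid | COc1cc(OC)c(C(=O)O)c(CCc2ccc(OC)cc2)c1 | intermediate
11 | methyl 2,4-dimethoxy-6-[2-(4-methoxyphenyl)ethyl]benzoate | COC(=O)c1c(OC)cc(OC)cc1CCc1ccc(OC)cc1 | intermediate
12 | methyl 2,4-dihydroxy-6-[2-(4-hydroxyphenyl)ethyl]benzoate | COC(=O)c1c(O)cc(O)cc1CCc1ccc(O)cc1 | intermediate
13 | 1-bromo-3-methylbut-2-ene | CC(C)=CCBr | starting material
14 | sodium 3-hydroxy-5-[2-(4-hydroxyphenyl)ethyl]-4-(methoxycarbonyl)phenolate | [Na+].COC(=O)c1c(O)cc([O-])cc1CCc1ccc(O)cc1 | intermediate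
15 | methyl 2,4-dihydroxy-6-[2-(4-hydroxyphenyl)ethyl]-3-(3-methylbut-2-enyl)benzoate | COC(=O)c1c(O)c(CC=C(C)C)c(O)cc1CCc1ccc(O)cc1 | intermediate
16 | 3-methylbut-2-enal | CC(C)=CC=O | starting material
17 | methyl (5Z)-2-hydroxy-6-[2-(4-hydroxyphenyl)ethyl]-3-(3-methylbut-2-enyl)-5-(3-methylbut-2-enylidene)-4-oxocyclohexa-1(6),2-diene-1-carboxylate (ortho-quinone methide of 15) | CC(C)=C/C=C1\C(=O)C(CC=C(C)C)=C(O)C(C(=O)OC)=C1CCc1ccc(O)cc1 | intermediate
18 | methyl 7-hydroxy-5-[2-(4-hydroxyphenyl)ethyl]-2,2-dimethyl-8-(3-methylbut-2-enyl)-2H-chromene-6-carboxylate | COC(=O)c1c(O)c(CC=C(C)C)c2c(c1CCc1ccc(O)cc1)C=CC(C)(C)O2 | target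

## Step count and least certain steps

Total step count: 7. Longest linear sequence: 7 steps (1 → 2 → 3 → 10 → 11 → 12 → 15 → 18); 4, 5, 13 and 16 are bought.

**Step 3 (key step).** What is most likely to go wrong:
- decay of 3 before it is used (proton abstraction from the solvent or β-elimination on warming);
- incomplete metalation of 4;
- addition of 6 rather than 3 to aryne 7, which leads to biaryls;
- carboxylation of the surplus 3 to a second acid that has to be separated.

The fallback sets out from 2 and returns at 10, and replaces the aryne by classical electrophilic substitution. Zinc insertion into 2 (Zn dust, LiCl, THF) should give [2-(4-methoxyphenyl)ethyl]zinc iodide F1. Negishi coupling of it with commercial 1-bromo-3,5-dimethoxybenzene (Pd(OAc)2, SPhos, THF) should give 1,3-dimethoxy-5-[2-(4-methoxyphenyl)ethyl]benzene F2. Vilsmeier–Haack formylation (POCl3, DMF) goes para to one methoxy group and ortho to the other, next to the chain, while the mono-oxygenated ring C does not react, and should give 2,4-dimethoxy-6-[2-(4-methoxyphenyl)ethyl]benzaldehyde F3. Pinnick oxidation (NaClO2, NaH2PO4, 2-methylbut-2-ene, t-BuOH/water) then leads back to 10.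

**Step 6.** The phenolate can react at oxygen, at the other ortho carbon (the future C4a), twice, or, after proton exchange, on ring C. Selectivity here rests on ion pairing, charge distribution and sterics, not on a directing element, so this is the weakest step after the key step. The fallback sets out from 12 and returns at 15, and uses a sigmatropic shift in place of intermolecular C-alkylation.
- The acidic hydroxyl para to the ester is etherified with 3-chloro-3-methylbut-1-yne (K2CO3, KI, acetone) to methyl 2-hydroxy-6-[2-(4-hydroxyphenyl)ethyl]-4-[(2-methylbut-3-yn-2-yl)oxy]benzoate F4.
- The alkyne is half-hydrogenated (H2, Pd/CaCO3 poisoned with Pb(OAc)2, quinoline, EtOAc) to methyl 2-hydroxy-6-[2-(4-hydroxyphenyl)ethyl]-4-[(2-methylbut-3-en-2-yl)oxy]benzoate F5.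
- Heating (toluene, 110 °C) triggers an aromatic Claisen rearrangement. The hydrogen-bonded salicylate fixes double-bond character between the ether carbon and the carbon between the oxygens, so the allyl unit should migrate there. It arrives inverted, as a normal prenyl group, and tautomerisation gives 15.

**Step 7.** Carbon–carbon bond formation at the future C4a, flanked by a hydroxyl and the phenethyl CH2, may be slow. Self-condensation of 16 or acid-induced closure of the prenyl group onto a neighbouring hydroxyl could then take over on prolonged heating. The fallback sets out from 15 and returns at 18, and delivers the three-carbon unit intramolecularly. The hydroxyl para to the ester is etherified with 3-chloro-3-methylbut-1-yne (K2CO3, KI, acetone; one equivalent of base, so that the less acidic ring-C phenol stays protonated) to methyl 2-hydroxy-6-[2-(4-hydroxyphenyl)ethyl]-3-(3-methylbut-2-enyl)-4-[(2-methylbut-3-yn-2-yl)oxy]benzoate F6. Heating (xylene, 140 °C) starts a propargyl Claisen rearrangement to the only free ortho carbon, and hydrogen shift leads to the same ortho-quinone methide 17, which closes to 18.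

**Step 5.** Once boron is chelated between the oxygen ortho to the ester and the carbonyl group, the ester methyl group may be lost by the same SN2 mechanism that cleaves the ethers. The fallback sets out from 10 and returns at 12, and reverses the order of the two operations. Acid 10 is itself demethylated (BBr3, CH2Cl2, −78 °C → rt) to 2,4-dihydroxy-6-[2-(4-hydroxyphenyl)ethyl]benzoic acid F7, where there is no ester to lose. The carboxyl group alone is then methylated under conditions too weakly basic to ionise the phenols appreciably (KHCO3, MeI, DMF, rt), giving 12. F7 must not be heated, because β-resorcylic acids decarboxylate.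

## Further compounds

F1 | step 3 | [2-(4-methoxyphenyl)ethyl]zinc iodide | COc1ccc(CC[Zn]I)cc1
F2 | step 3 | 1,3-dimethoxy-5-[2-(4-methoxyphenyl)ethyl]benzene | COc1ccc(CCc2cc(OC)cc(OC)c2)cc1
F3 | step 3 | 2,4-dimethoxy-6-[2-(4-methoxyphenyl)ethyl]benzaldehyde | COc1cc(OC)c(C=O)c(CCc2ccc(OC)cc2)c1
F4 | step 6 | methyl 2-hydroxy-6-[2-(4-hydroxyphenyl)ethyl]-4-[(2-methylbut-3-yn-2-yl)oxy]benzoate | COC(=O)c1c(O)cc(OC(C)(C)C#C)cc1CCc1ccc(O)cc1
F5 | step 6 | methyl 2-hydroxy-6-[2-(4-hydroxyphenyl)ethyl]-4-[(2-methylbut-3-en-2-yl)oxy]benzoate | COC(=O)c1c(O)cc(OC(C)(C)C=C)cc1CCc1ccc(O)cc1
F6 | step 7 | methyl 2-hydroxy-6-[2-(4-hydroxyphenyl)ethyl]-3-(3-methylbut-2-enyl)-4-[(2-methylbut-3-yn-2-yl)oxy]benzoate | COC(=O)c1c(O)c(CC=C(C)C)c(OC(C)(C)C#C)cc1CCc1ccc(O)cc1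
F7 | step 5 | 2,4-dihydroxy-6-[2-(4-hydroxyphenyl)ethyl]benzoic acid | O=C(O)c1c(O)cc(O)cc1CCc1ccc(O)cc1
A1 | alternative 1 | methyl 7-methyl-3-oxooct-6-enoate | COC(=O)CC(=O)CCC=C(C)C
A2 | alternative 1 | methyl (E)-5-(4-hydroxyphenyl)pent-2-enoate | COC(=O)/C=C/CCc1ccc(O)cc1
A3 | alternative 1 | racemic trans methyl 2-hydroxy-6-[2-(4-hydroxyphenyl)ethyl]-3-(3-methylbut-2-enyl)-4-oxocyclohex-2-ene-1-carboxylate (one enantiomer drawn) | COC(=O)[C@@H]1[C@@H](CCc2ccc(O)cc2)CC(=O)C(CC=C(C)C)=C1O
A4 | alternative 2 | 3-bromo-5-methoxybenzyne (1-bromo-2,3-didehydro-5-methoxybenzene) | BrC1=CC(OC)=CC#C1
A5 | alternative 2 | 5-bromo-7-methoxy-2,2-dimethyl-2H-chromene | COc1cc(Br)c2C=CC(C)(C)Oc2c1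
A6 | alternative 3 | 1-iodo-2,4-bis(methoxymethoxy)-3-(3-methylbut-2-enyl)benzene | COCOc1ccc(I)c(OCOC)c1CC=C(C)C
A7 | alternative 3 | 1-(2-iodoethyl)-4-(methoxymethoxy)benzene | COCOc1ccc(CCI)cc1
A8 | alternative 3 | 2-methylbut-3-en-2-ol | CC(C)(O)C=C
A9 | alternative 3 | (E)-4-{2,4-bis(methoxymethoxy)-3-(3-methylbut-2-enyl)-6-[2-(4-methoxymethoxyphenyl)ethyl]phenyl}-2-methylbut-3-en-2-ol | COCOc1cc(CCc2ccc(OCOC)cc2)c(/C=C/C(C)(C)O)c(OCOC)c1CC=C(C)C
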